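If capture of X by E, at 0.0437 min⁻¹ with E as charged, is faster than the passage of L into solution at 0.00406 min⁻¹, then [X] stays low and nearly steady, and I can reckon this flask by hand.

    L ⇌ X, rate k1*(csat - [X]) (k1 = 0.00406 min⁻¹, csat = 4.5 mM)
    E + X → E.X (k2 = 0.437 M⁻¹ min⁻¹)
    E.X ⇌ D (K3 = 3.0, k3 = 6.43 × 10⁻⁴ min⁻¹)
    2 X → X2 (k4 = 0.101 M⁻¹ min⁻¹)

E 0.10 M; L 4.5 mM (held); time 40 h

- two of one species on the left: rate k times its square, two consumed each time
- at the start none of X is dissolved
- run time (flask): 40 h

- amount of E.X at 40 h, in percent of the E charged
- concentration of X in solution at 40 h, in percent of saturation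

Setting passage equal to capture is a quasi-steady state for X. It gives one quantity, the capture point, the transfer coefficient divided by the capture constant, 9.29 mM, which is the [E] at which the two pulls on X are equal:

[X]/csat = capture point / (capture point + [E])

First round, with E as charged and the pairing of two X left out for now:

[X] = 0.383 mM, so X taken up = 40.1 mM, so [E] = 59.9 mM and [X] = 0.604 mM

I keep the pairing of two X out, because at this [X] and [E] it takes X at 1.22 × 10⁻⁴ min⁻¹, slower than capture at 0.0262 min⁻¹. E.X and D relax together at 8.57 × 10⁻⁴ min⁻¹. With a steady feed, the share of bound E still E.X at the end is 56.8%, so y is 22.8%.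

The weak link is the uptake, which I reckoned at the starting [X] although [X] rises. So I go round again with the mean of the two levels:

X taken up = 39.0 mM, so [E] = 61.0 mM, [X] = 0.595 mM, sat = 13.2%, y = 22.2%

The forecast says 21.8% and 13%, with “so 38.6 mM reacted” where I have 39.0 mM.

The flask gives y 21.9% and sat 13.0%, with 61% of E left. Its own [E] put into the capture point gives 13.1% of saturation. This flask is not at rest: at 400 h E is down to 0%, D has grown from 16.7% to 75.0%, and [X] reads 0.00379 M. E.X ends at 25.0%, after 30.8% at 80.0 h, and D to E.X then stands at 3.00.

In the neighbour flask with 0.25 M of E, the same capture point gives [X] = 0.161 mM at the start, an uptake of 42.3 mM, 83.1% of E left and a final [X] of 0.193 mM. That flask gives 83% and 0.192 mM.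

All constants stand for no real mixture.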